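**Retrosynthetic overview**

1. Target ⇐ its hexabenzyl ether (hydrogenolysis). Ring C (O1–C2–C3–C4–C4a–C8a) is the only ring made in the synthesis and therefore the last: its O1–C2 bond is closed by a catalyst-controlled intramolecular oxa-Michael addition on an acyclic, achiral benzylidene β-ketoester, and the auxiliary CO2tBu on C3 is expelled in the same flask.
2. Enabling feature: ring C is a β-aryloxy ketone, O1–C2–C3–C4(=O), the retron of a conjugate addition of the C8a oxygen to C2. C3, α to the C4 carbonyl, can carry a temporary ester that binds the catalyst. Of the three A-ring oxygens only the one on C8a is left free (the ortho-OH chelated to the acyl C=O), so O5 and O7 stay capped and only O1 can close.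
3. Benzylidene β-ketoester ⇐ Knoevenagel with benzaldehyde ⇐ tert-butyl β-ketoester ⇐ fully substituted 2-hydroxy-4,6-bis(benzyloxy)acetophenone ⇐ two iodination/Negishi benzylation cycles (first ortho to the free OH, the future C8; then the last ring position, the future C6).
4. Tribenzyl chain chloride ⇐ two Suzuki benzylation/chlorination cycles from 2-(benzyloxy)benzyl chloride and one bifunctional aryl boronate that is used twice.
5. Ring order: all six benzene rings are bought; ring C is the single ring-closing event.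

Key step: step 15

Assumption: in step 15 the sense of induction is set by the catalyst alone; the quinidine-derived thiourea is written as the pseudoenantiomer expected to give 2S, the quinine-derived one being its counterpart for the antipode.

Short name used below: "trimer-benzyl" = 2-(benzyloxy)-5-[[2-(benzyloxy)-5-[2-(benzyloxy)benzyl]phenyl]methyl]benzyl, the benzyl group of chloride 9.

**Route**

Step 1
Reactants: 1 [2-(benzyloxy)phenyl]methanol
Product: 2 1-(benzyloxy)-2-(chloromethyl)benzene
Conditions: SOCl2 (1.2 equiv), DMF (cat.), CH2Cl2, 0 °C to rt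
Reagents that add atoms: thionyl chloride, O=S(Cl)Cl
Why: Deoxychlorination of a benzylic alcohol through its chlorosulfite should be clean and leaves the aryl benzyl ether untouched.

Step 2
Reactants: 3 4-bromo-2-(hydroxymethyl)phenol
Product: 4 [2-(benzyloxy)-5-bromophenyl]methanol
Conditions: BnBr (1.05 equiv), K2CO3, acetone, reflux
Reagents that add atoms: benzyl bromide, BrCc1ccccc1
Why: Williamson etherification; carbonate deprotonates only the phenol, so the benzylic alcohol should stay free.

Step 3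
Reactants: 4 [2-(benzyloxy)-5-bromophenyl]methanol
Product: 5 [2-(benzyloxy)-5-(4,4,5,5-tetramethyl-1,3,2-dioxaborolan-2-yl)phenyl]methanol
Conditions: B2pin2 (1.1 equiv), Pd(dppf)Cl2 (3 mol%), KOAc (3 equiv), 1,4-dioxane, 85 °C
Reagents that add atoms: bis(pinacolato)diboron, CC1(C)OB(OC1(C)C)B1OC(C)(C)C(C)(C)O1
Why: Miyaura borylation of the aryl bromide tolerates the free primary alcohol and the benzyl ether.

Step 4
Reactants: 2 1-(benzyloxy)-2-(chloromethyl)benzene; 5 [2-(benzyloxy)-5-(4,4,5,5-tetramethyl-1,3,2-dioxaborolan-2-yl)phenyl]methanol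
Product: 6 [2-(benzyloxy)-5-[2-(benzyloxy)benzyl]phenyl]methanol
Conditions: Pd(OAc)2 (2 mol%), SPhos (4 mol%), K3PO4 (2 equiv), THF/H2O (10:1), 60 °C
Reagents that add atoms: none
Why: Suzuki–Miyaura coupling of a benzylic chloride with an aryl pinacol boronate forms the diarylmethane bond para to the oxygen of the new ring, and the untouched CH2OH is the handle for the next cycle.

Step 5
Reactants: 6 [2-(benzyloxy)-5-[2-(benzyloxy)benzyl]phenyl]methanol
Product: 7 1-(benzyloxy)-4-[2-(benzyloxy)benzyl]-2-(chloromethyl)benzene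
Conditions: SOCl2 (1.2 equiv), DMF (cat.), CH2Cl2, 0 °C to rt
Reagents that add atoms: thionyl chloride, O=S(Cl)Cl
Why: Deoxychlorination of the benzylic alcohol as in step 1; diarylmethane and benzyl ethers are inert.

Step 6
Reactants: 7 1-(benzyloxy)-4-[2-(benzyloxy)benzyl]-2-(chloromethyl)benzene; 5 [2-(benzyloxy)-5-(4,4,5,5-tetramethyl-1,3,2-dioxaborolan-2-yl)phenyl]methanol
Product: 8 [2-(benzyloxy)-5-[[2-(benzyloxy)-5-[2-(benzyloxy)benzyl]phenyl]methyl]phenyl]methanol
Conditions: Pd(OAc)2 (2 mol%), SPhos (4 mol%), K3PO4 (2 equiv), THF/H2O (10:1), 60 °C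
Reagents that add atoms: none
Why: Second Suzuki–Miyaura coupling of a benzylic chloride with the same boronate, which repeats the ortho-CH2/para linkage of the chain.

Step 7
Reactants: 8 [2-(benzyloxy)-5-[[2-(benzyloxy)-5-[2-(benzyloxy)benzyl]phenyl]methyl]phenyl]methanol
Product: 9 1-(benzyloxy)-4-[[2-(benzyloxy)-5-[2-(benzyloxy)benzyl]phenyl]methyl]-2-(chloromethyl)benzene
Conditions: SOCl2 (1.2 equiv), DMF (cat.), CH2Cl2, 0 °C to rt
Reagents that add atoms: thionyl chloride, O=S(Cl)Cl
Why: Deoxychlorination of the benzylic alcohol as in steps 1 and 5.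

Step 8
Reactants: 10 1-(2,4,6-trihydroxyphenyl)ethanone
Product: 11 1-[2,4-bis(benzyloxy)-6-hydroxyphenyl]ethanone
Conditions: BnBr (2.05 equiv), K2CO3 (2.2 equiv), DMF, 0 °C to rt
Reagents that add atoms: benzyl bromide, BrCc1ccccc1
Why: Williamson etherification stops at the diether because the last ortho-OH is chelated to the acetyl C=O; this free OH becomes O1.

Step 9
Reactants: 11 1-[2,4-bis(benzyloxy)-6-hydroxyphenyl]ethanone
Product: 12 1-[4,6-bis(benzyloxy)-2-hydroxy-3-iodophenyl]ethanone
Conditions: BnMe3N·ICl2 (1.05 equiv), NaHCO3, CH2Cl2/MeOH, rt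
Reagents that add atoms: benzyltrimethylammonium dichloroiodate, C[N+](C)(C)Cc1ccccc1.Cl[I-]Cl
Why: Electrophilic aromatic iodination of the phenol is expected ortho to the free chelated OH (C3) and not at C5, which is flanked by two benzyloxy groups; this fixes the future C8.

Step 10
Reactants: 12 1-[4,6-bis(benzyloxy)-2-hydroxy-3-iodophenyl]ethanone; 2 1-(benzyloxy)-2-(chloromethyl)benzene
Product: 14 1-[4,6-bis(benzyloxy)-3-[2-(benzyloxy)benzyl]-2-hydroxyphenyl]ethanone, via [2-(benzyloxy)benzyl]zinc chloride 13 (not isolated)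
Conditions: (i) 2, Zn dust, LiCl, THF, 25 °C; (ii) 12, Pd(OAc)2 (2 mol%), SPhos (4 mol%), THF, 25 to 50 °C, slow addition of 13 (1.5 equiv)
Reagents that add atoms: none
Why: Negishi cross-coupling; LiCl-promoted zinc insertion into the benzylic C–Cl bond gives the benzylzinc chloride, which Pd/SPhos should couple with the hindered aryl iodide faster than the chelated phenol protonates it, and which does not add to the aryl ketone.

Step 11
Reactants: 14 1-[4,6-bis(benzyloxy)-3-[2-(benzyloxy)benzyl]-2-hydroxyphenyl]ethanone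
Product: 15 1-[4,6-bis(benzyloxy)-3-[2-(benzyloxy)benzyl]-2-hydroxy-5-iodophenyl]ethanone
Conditions: BnMe3N·ICl2 (1.05 equiv), NaHCO3, CH2Cl2/MeOH, rt
Reagents that add atoms: benzyltrimethylammonium dichloroiodate, C[N+](C)(C)Cc1ccccc1.Cl[I-]Cl
Why: Electrophilic aromatic iodination at the only open position of the phenolic ring (para to the free OH); the benzyl-ether rings are not activated enough to react under bicarbonate buffering.

Step 12
Reactants: 15 1-[4,6-bis(benzyloxy)-3-[2-(benzyloxy)benzyl]-2-hydroxy-5-iodophenyl]ethanone; 9 1-(benzyloxy)-4-[[2-(benzyloxy)-5-[2-(benzyloxy)benzyl]phenyl]methyl]-2-(chloromethyl)benzene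
Product: 17 1-[4,6-bis(benzyloxy)-3-[2-(benzyloxy)benzyl]-2-hydroxy-5-(trimer-benzyl)phenyl]ethanone, via trimer-benzylzinc chloride 16 (not isolated)
Conditions: (i) 9, Zn dust, LiCl, THF, 25 °C; (ii) 15, Pd(OAc)2 (3 mol%), SPhos (6 mol%), THF, 50 °C, slow addition of 16 (1.5 equiv)
Reagents that add atoms: none
Why: Second Negishi cross-coupling of the same kind, with SPhos chosen for the iodide flanked by two benzyloxy groups; it places the chain on the carbon between O5 and O7.

Step 13
Reactants: 17 1-[4,6-bis(benzyloxy)-3-[2-(benzyloxy)benzyl]-2-hydroxy-5-(trimer-benzyl)phenyl]ethanone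
Product: 18 tert-butyl 3-[4,6-bis(benzyloxy)-3-[2-(benzyloxy)benzyl]-2-hydroxy-5-(trimer-benzyl)phenyl]-3-oxopropanoate
Conditions: LiHMDS (3.3 equiv), THF, −78 °C; then Boc2O (1.1 equiv), −78 to 0 °C; aq. NH4Cl
Reagents that add atoms: di-tert-butyl dicarbonate, CC(C)(C)OC(=O)OC(=O)OC(C)(C)C
Why: Crossed-Claisen C-acylation; the phenoxide–enolate dianion should react with Boc2O at the unhindered enolate carbon (the chelated, doubly flanked phenoxide is the poorer nucleophile), and the third equivalent of base takes up the more acidic β-ketoester.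

Step 14
Reactants: 18 tert-butyl 3-[4,6-bis(benzyloxy)-3-[2-(benzyloxy)benzyl]-2-hydroxy-5-(trimer-benzyl)phenyl]-3-oxopropanoate; 19 benzaldehyde
Product: 20 tert-butyl 2-[4,6-bis(benzyloxy)-3-[2-(benzyloxy)benzyl]-2-hydroxy-5-(trimer-benzyl)benzoyl]-3-phenylprop-2-enoate (E/Z mixture)
Conditions: piperidine (10 mol%), AcOH (10 mol%), 4 Å MS, toluene, rt
Reagents that add atoms: none
Why: Knoevenagel condensation under piperidinium acetate catalysis; room temperature and molecular sieves are chosen to keep uncatalysed ring closure of the free phenol slow, and the alkene geometry need not be controlled.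

Step 15
Reactants: 20 tert-butyl 2-[4,6-bis(benzyloxy)-3-[2-(benzyloxy)benzyl]-2-hydroxy-5-(trimer-benzyl)benzoyl]-3-phenylprop-2-enoate (E/Z mixture)
Product: 23 (2S)-5,7-bis(benzyloxy)-8-[2-(benzyloxy)benzyl]-2-phenyl-6-(trimer-benzyl)chroman-4-one, via cyclised tert-butyl ester 21 (not isolated), via β-keto acid 22 (not isolated)
Conditions: (i) 9-amino(9-deoxy)epi-quinidine 3,5-bis(trifluoromethyl)phenyl thiourea (10 mol%), toluene, −25 °C; (ii) TsOH·H2O (2 equiv), 80 °C
Reagents that add atoms: none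
Why: The quinuclidine nitrogen of the bifunctional catalyst engages the only free phenol (the OH on the future C8a) while the thiourea hydrogen-bonds the 1,3-dicarbonyl unit, so that the phenol oxygen adds to the benzylidene carbon in an intramolecular oxa-Michael addition; TsOH then cleaves the tert-butyl ester to isobutene and the β-keto acid, which loses CO2. The closest known reaction type is the cinchona-thiourea-catalysed cyclisation of 2-hydroxyaryl benzylidene β-ketoesters to flavanones with acid-induced decarboxylation in the same flask. Ring C (O1–C2–C3–C4–C4a–C8a) is closed in the 6-endo-trig mode by formation of the O1–C2 bond. C2, the only stereocentre of the target, is set under catalyst control (the bound substrate exposes one face of the benzylidene carbon to the activated phenol; no other stereocentre is present), the E and Z alkylidenes can equilibrate through reversible amine addition, and the labile C3 centre vanishes on decarboxylation, so that the isomer mixture should converge on one flavanone. The step needs site selectivity between O1 and O5 and enantiofacial selectivity: the first is secured because O5 and O7 are benzyl ethers and only the chelated C8a–OH can reach C2, the second by the low temperature and by the CO2tBu group, which makes closure fast and catalyst-bound and whose removal afterwards closes the retro-oxa-Michael path to racemisation.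

Step 16
Reactants: 23 (2S)-5,7-bis(benzyloxy)-8-[2-(benzyloxy)benzyl]-2-phenyl-6-(trimer-benzyl)chroman-4-one
Product: 24 sarmentosumin B
Conditions: H2 (1 atm), 10% Pd/C, EtOAc/MeOH, rt
Reagents that add atoms: none
Why: Catalytic hydrogenolysis of the six aryl benzyl ethers; primary O-benzyl groups should be cleaved faster than the cyclic benzylic C2–O1 bond, and neutral conditions avoid the base-induced ring opening that would racemise C2.

**Compound list**

1 | [2-(benzyloxy)phenyl]methanol | OCc1ccccc1OCc1ccccc1 | starting material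
2 | 1-(benzyloxy)-2-(chloromethyl)benzene | ClCc1ccccc1OCc1ccccc1 | intermediate
3 | 4-bromo-2-(hydroxymethyl)phenol (5-bromo-2-hydroxybenzyl alcohol) | OCc1cc(Br)ccc1O | starting material
4 | [2-(benzyloxy)-5-bromophenyl]methanol | OCc1cc(Br)ccc1OCc1ccccc1 | intermediate
5 | [2-(benzyloxy)-5-(4,4,5,5-tetramethyl-1,3,2-dioxaborolan-2-yl)phenyl]methanol | OCc1cc(B2OC(C)(C)C(C)(C)O2)ccc1OCc1ccccc1 | intermediate
6 | [2-(benzyloxy)-5-[2-(benzyloxy)benzyl]phenyl]methanol | OCc1cc(Cc2ccccc2OCc2ccccc2)ccc1OCc1ccccc1 | intermediate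
7 | 1-(benzyloxy)-4-[2-(benzyloxy)benzyl]-2-(chloromethyl)benzene | ClCc1cc(Cc2ccccc2OCc2ccccc2)ccc1OCc1ccccc1 | intermediate
8 | [2-(benzyloxy)-5-[[2-(benzyloxy)-5-[2-(benzyloxy)benzyl]phenyl]methyl]phenyl]methanol | OCc1cc(Cc2cc(Cc3ccccc3OCc3ccccc3)ccc2OCc2ccccc2)ccc1OCc1ccccc1 | intermediate
9 | 1-(benzyloxy)-4-[[2-(benzyloxy)-5-[2-(benzyloxy)benzyl]phenyl]methyl]-2-(chloromethyl)benzene (trimer-benzyl chloride) | ClCc1cc(Cc2cc(Cc3ccccc3OCc3ccccc3)ccc2OCc2ccccc2)ccc1OCc1ccccc1 | intermediate
10 | 1-(2,4,6-trihydroxyphenyl)ethanone | CC(=O)c1c(O)cc(O)cc1O | starting material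
11 | 1-[2,4-bis(benzyloxy)-6-hydroxyphenyl]ethanone | CC(=O)c1c(O)cc(OCc2ccccc2)cc1OCc1ccccc1 | intermediate
12 | 1-[4,6-bis(benzyloxy)-2-hydroxy-3-iodophenyl]ethanone | CC(=O)c1c(O)c(I)c(OCc2ccccc2)cc1OCc1ccccc1 | intermediate
13 | [2-(benzyloxy)benzyl]zinc chloride | Cl[Zn]Cc1ccccc1OCc1ccccc1 | intermediate
14 | 1-[4,6-bis(benzyloxy)-3-[2-(benzyloxy)benzyl]-2-hydroxyphenyl]ethanone | CC(=O)c1c(O)c(Cc2ccccc2OCc2ccccc2)c(OCc2ccccc2)cc1OCc1ccccc1 | intermediate
15 | 1-[4,6-bis(benzyloxy)-3-[2-(benzyloxy)benzyl]-2-hydroxy-5-iodophenyl]ethanone | CC(=O)c1c(O)c(Cc2ccccc2OCc2ccccc2)c(OCc2ccccc2)c(I)c1OCc1ccccc1 | intermediate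
16 | trimer-benzylzinc chloride | Cl[Zn]Cc1cc(Cc2cc(Cc3ccccc3OCc3ccccc3)ccc2OCc2ccccc2)ccc1OCc1ccccc1 | intermediate
17 | 1-[4,6-bis(benzyloxy)-3-[2-(benzyloxy)benzyl]-2-hydroxy-5-(trimer-benzyl)phenyl]ethanone | CC(=O)c1c(O)c(Cc2ccccc2OCc2ccccc2)c(OCc2ccccc2)c(Cc2cc(Cc3cc(Cc4ccccc4OCc4ccccc4)ccc3OCc3ccccc3)ccc2OCc2ccccc2)c1OCc1ccccc1 | intermediate
18 | tert-butyl 3-[4,6-bis(benzyloxy)-3-[2-(benzyloxy)benzyl]-2-hydroxy-5-(trimer-benzyl)phenyl]-3-oxopropanoate | CC(C)(C)OC(=O)CC(=O)c1c(O)c(Cc2ccccc2OCc2ccccc2)c(OCc2ccccc2)c(Cc2cc(Cc3cc(Cc4ccccc4OCc4ccccc4)ccc3OCc3ccccc3)ccc2OCc2ccccc2)c1OCc1ccccc1 | intermediate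
19 | benzaldehyde | O=Cc1ccccc1 | starting material
20 | tert-butyl 2-[4,6-bis(benzyloxy)-3-[2-(benzyloxy)benzyl]-2-hydroxy-5-(trimer-benzyl)benzoyl]-3-phenylprop-2-enoate (E/Z mixture; geometry left open) | CC(C)(C)OC(=O)C(=Cc1ccccc1)C(=O)c1c(O)c(Cc2ccccc2OCc2ccccc2)c(OCc2ccccc2)c(Cc2cc(Cc3cc(Cc4ccccc4OCc4ccccc4)ccc3OCc3ccccc3)ccc2OCc2ccccc2)c1OCc1ccccc1 | intermediate
21 | tert-butyl (2S)-5,7-bis(benzyloxy)-8-[2-(benzyloxy)benzyl]-4-oxo-2-phenyl-6-(trimer-benzyl)chromane-3-carboxylate (C3 stereolabile; left open) | O=C1C(C(=O)OC(C)(C)C)[C@@H](c2ccccc2)Oc2c(Cc3ccccc3OCc3ccccc3)c(OCc3ccccc3)c(Cc3cc(Cc4cc(Cc5ccccc5OCc5ccccc5)ccc4OCc4ccccc4)ccc3OCc3ccccc3)c(OCc3ccccc3)c21 | intermediate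
22 | (2S)-5,7-bis(benzyloxy)-8-[2-(benzyloxy)benzyl]-4-oxo-2-phenyl-6-(trimer-benzyl)chromane-3-carboxylic acid (C3 stereolabile; left open) | O=C1C(C(=O)O)[C@@H](c2ccccc2)Oc2c(Cc3ccccc3OCc3ccccc3)c(OCc3ccccc3)c(Cc3cc(Cc4cc(Cc5ccccc5OCc5ccccc5)ccc4OCc4ccccc4)ccc3OCc3ccccc3)c(OCc3ccccc3)c21 | intermediate
23 | (2S)-5,7-bis(benzyloxy)-8-[2-(benzyloxy)benzyl]-2-phenyl-6-(trimer-benzyl)chroman-4-one | O=C1C[C@@H](c2ccccc2)Oc2c(Cc3ccccc3OCc3ccccc3)c(OCc3ccccc3)c(Cc3cc(Cc4cc(Cc5ccccc5OCc5ccccc5)ccc4OCc4ccccc4)ccc3OCc3ccccc3)c(OCc3ccccc3)c21 | intermediate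
24 | sarmentosumin B, (2S)-5,7-dihydroxy-8-(2-hydroxybenzyl)-6-[2-hydroxy-5-[[2-hydroxy-5-(2-hydroxybenzyl)phenyl]methyl]benzyl]-2-phenylchroman-4-one | O=C1C[C@@H](c2ccccc2)Oc2c(Cc3ccccc3O)c(O)c(Cc3cc(Cc4cc(Cc5ccccc5O)ccc4O)ccc3O)c(O)c21 | target

**Totals**

Total step count: 16.
Longest linear sequence: 11 steps (steps 2–7, then 12–16; from 3 through 4, 5, 6, 7, 8, 9, 17, 18, 20, 23 to 24).

**Steps most likely to fail**

1. Step 15. What may go wrong: poor enantiofacial discrimination or slow ring closure, because the attacking phenol is flanked by the C8 benzyl group and the aroyl unit is twisted by two ortho substituents; reaction of the E and Z alkylidenes through opposite faces without prior equilibration; retro-oxa-Michael racemisation before decarboxylation is complete.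
Fallback, from 17, returning at 23: acetophenone 17 is condensed with benzaldehyde 19 (KOH, EtOH/THF, rt; Claisen–Schmidt) to the (E)-2'-hydroxychalcone F1. NaOAc in refluxing EtOH closes F1 by the uncatalysed oxa-Michael addition, again only through the one free phenol, to the racemic hexabenzyl flavanone F2. Preparative chromatography on a chiral stationary phase separates 23 from the (2R)-enantiomer F3, which is reopened and reclosed with base and returned to the separation. The stereocentre then comes from resolution, not from catalysis, and no ester has to be installed or removed.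

2. Step 12. What may go wrong: sluggish oxidative addition and transmetalation at the iodide flanked by two benzyloxy groups, so that protonolysis by the free phenol and homocoupling of the large benzylic zinc reagent take over.
Fallback, from phenol 14 together with benzylic alcohol 8, returning at 17: Lewis-acid-catalysed Friedel–Crafts benzylation (Sc(OTf)3 10 mol%, MeNO2/CH2Cl2, rt). The ortho-alkoxy-stabilised benzylic cation from 8 should attack C5 of 14, the only open position of the most electron-rich ring, para to the free OH. Steps 7, 11 and 12 are then not needed, and the fallback makes no compound outside the list (F0).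

3. Step 16. What may go wrong: over-reduction, i.e. hydrogenolysis of the cyclic benzylic C2–O1 bond or reduction of the C4 carbonyl, while the two flanked A-ring benzyl ethers are still being cleaved.
Fallback, from 23, returning at 24: Lewis-acid dealkylation with BCl3 and pentamethylbenzene as cation scavenger (CH2Cl2, −78 °C). The benzyl groups are transferred to the scavenger without hydrogen or metal, so neither the C2–O1 bond nor the ketone can be reduced. The fallback makes no compound outside the list (F0).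

Further compounds
F1 | step 15 | (E)-1-[4,6-bis(benzyloxy)-3-[2-(benzyloxy)benzyl]-2-hydroxy-5-(trimer-benzyl)phenyl]-3-phenylprop-2-en-1-one | O=C(/C=C/c1ccccc1)c1c(O)c(Cc2ccccc2OCc2ccccc2)c(OCc2ccccc2)c(Cc2cc(Cc3cc(Cc4ccccc4OCc4ccccc4)ccc3OCc3ccccc3)ccc2OCc2ccccc2)c1OCc1ccccc1
F2 | step 15 | racemic 5,7-bis(benzyloxy)-8-[2-(benzyloxy)benzyl]-2-phenyl-6-(trimer-benzyl)chroman-4-one | O=C1CC(c2ccccc2)Oc2c(Cc3ccccc3OCc3ccccc3)c(OCc3ccccc3)c(Cc3cc(Cc4cc(Cc5ccccc5OCc5ccccc5)ccc4OCc4ccccc4)ccc3OCc3ccccc3)c(OCc3ccccc3)c21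
F3 | step 15 | (2R)-5,7-bis(benzyloxy)-8-[2-(benzyloxy)benzyl]-2-phenyl-6-(trimer-benzyl)chroman-4-one | O=C1C[C@H](c2ccccc2)Oc2c(Cc3ccccc3OCc3ccccc3)c(OCc3ccccc3)c(Cc3cc(Cc4cc(Cc5ccccc5OCc5ccccc5)ccc4OCc4ccccc4)ccc3OCc3ccccc3)c(OCc3ccccc3)c21
F0 | step 12 | none | none
F0 | step 16 | none | none
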